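**Plan**
- Retrosynthesis: the p-coumarate is cut first (built last on the axial C6 alcohol through a malonic half ester), then the C6 alcohol goes back to a ring B enone.
- Ring B carries its only oxygen on C6, flanked by C5 and C7; with C6 as a ketone both neighbours are nucleophilic, while C10 and C8 (1,3-related through C9) are the β-carbon and the carbonyl carbon of an enal. Cutting C5–C10 and C7–C8 therefore opens both rings to an acyclic 9-oxofarnesal-type keto enal.
- Forward: one amine-catalysed Michael/aldol-condensation cascade closes ring A (C5–C10, quaternary C10) and then ring B (C7–C8).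
- The keto enal is assembled from 3-methylanisole (Birch reduction and ozonolysis give the Z alkene that becomes the ring A alkene), isobutylmagnesium bromide and an acetoacetate enol triflate (Negishi coupling).
- Stereochemistry: C10 from the chiral imidazolidinone (face control on the iminium ion); C5 by kinetic protonation anti to the angular methyl; C7 by axial protonation of the conjugate-reduction enolate; C6 by hydride attack anti to the angular methyl.

Key step: step 9

Remark: positions are given in eudesmane numbering (ring A = C1–C5, C10; ring B = C5–C10; methyls on C4 and C10, isopropyl on C7, oxygen on C6); the iminium ion of the β,β-disubstituted enal is assumed to react through its E isomer.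

**Route**

Step 1
Reactants: 1 3-methylanisole
Product: 2 1-methoxy-5-methylcyclohexa-1,4-diene
Conditions: Li, NH3 (l), t-BuOH, THF, −78 → −33 °C
Reagents that add atoms: none
Why: Birch reduction of an anisole should leave both donor substituents on sp2 carbons, giving the 1,4-diene with an enol ether and a trisubstituted alkene.

Step 2
Reactants: 2 1-methoxy-5-methylcyclohexa-1,4-diene
Product: 3 methyl (3Z)-6-hydroxy-3-methylhex-3-enoate
Conditions: O3 (1 equiv), CH2Cl2/MeOH, pyridine, −78 °C; then NaBH4, −78 → 0 °C
Reagents that add atoms: ozone, O=[O+][O-]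
Why: Ozonolysis should select the electron-rich enol ether double bond, the methoxy carbon becoming the methyl ester and the other carbon the alcohol after reductive work-up, and the Z geometry of the remaining alkene is fixed because both of its chain substituents came from the ring.

Step 3
Reactants: 3 methyl (3Z)-6-hydroxy-3-methylhex-3-enoate
Product: 5 (6Z)-9-hydroxy-2,6-dimethylnon-6-en-4-one, via N-methoxy-N-methylamide 4 (not isolated)
Conditions: MeNH(OMe)·HCl, i-PrMgCl, THF, −20 °C; then i-BuMgBr, −20 → 0 °C; aq. NH4Cl
Reagents that add atoms: isobutylmagnesium bromide, CC(C)C[Mg]Br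
Why: Weinreb ketone synthesis in one flask, in which the chelated tetrahedral intermediate should stop the Grignard addition at the ketone and the low temperature should keep the β,γ-alkene in place.

Step 4
Reactants: 5 (6Z)-9-hydroxy-2,6-dimethylnon-6-en-4-one
Product: 6 (6Z)-9-iodo-2,6-dimethylnon-6-en-4-one
Conditions: I2, PPh3, imidazole, CH2Cl2, 0 °C
Reagents that add atoms: iodine, II
Why: Appel-type iodination of the primary alcohol under near-neutral conditions that the β,γ-unsaturated ketone should tolerate.

Step 5
Reactants: 7 ethyl 3-oxobutanoate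
Product: 8 ethyl (2E)-3-{[(trifluoromethyl)sulfonyl]oxy}but-2-enoate
Conditions: Tf2O, aq. Me4NOH, hexanes, 5 → 23 °C
Reagents that add atoms: trifluoromethanesulfonic anhydride, O=S(=O)(OS(=O)(=O)C(F)(F)F)C(F)(F)F
Why: O-sulfonylation of the non-chelated tetramethylammonium enolate of a β-keto ester should give the E enol triflate.

Step 6
Reactants: 6 (6Z)-9-iodo-2,6-dimethylnon-6-en-4-one, 8 ethyl (2E)-3-{[(trifluoromethyl)sulfonyl]oxy}but-2-enoate
Product: 10 ethyl (2E,6Z)-3,7,11-trimethyl-9-oxododeca-2,6-dienoate, via alkylzinc iodide 9 (not isolated)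
Conditions: Zn dust, LiCl, THF, 40 °C; then 8, Pd(PPh3)4 (5 mol %), THF, 50 °C
Reagents that add atoms: none
Why: Zinc insertion gives a ketone-tolerant primary alkylzinc iodide, and its Negishi coupling with the enol triflate should proceed with retention of the E geometry.

Step 7
Reactants: 10 ethyl (2E,6Z)-3,7,11-trimethyl-9-oxododeca-2,6-dienoate
Product: 11 (2E,6Z)-3,7,11-trimethyldodeca-2,6-diene-1,9-diol (C9 racemic)
Conditions: i-Bu2AlH (5 equiv), CH2Cl2, −78 → 0 °C; aq. potassium sodium tartrate
Reagents that add atoms: none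
Why: Hydride reduction with i-Bu2AlH should reduce the enoate 1,2 to the allylic alcohol and the ketone to a secondary alcohol whose configuration is irrelevant because it is oxidised in the next step.

Step 8
Reactants: 11 (2E,6Z)-3,7,11-trimethyldodeca-2,6-diene-1,9-diol
Product: 12 (2E,6Z)-3,7,11-trimethyl-9-oxododeca-2,6-dienal
Conditions: Dess–Martin periodinane, NaHCO3, CH2Cl2, 0 → 23 °C
Reagents that add atoms: none
Why: Buffered Dess–Martin oxidation should convert both alcohols at once, giving the E enal and the β,γ-unsaturated ketone without moving either alkene.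

Step 9
Reactants: 12 (2E,6Z)-3,7,11-trimethyl-9-oxododeca-2,6-dienal
Product: 14 (4aR)-4a,8-dimethyl-2-(propan-2-yl)-4a,5,6,8a-tetrahydronaphthalen-1(4H)-one (both C8a epimers), via keto aldehyde 13 (not isolated)
Conditions: (S)-2-tert-butyl-3-methylimidazolidin-4-one·CF3CO2H (20 mol %), CHCl3, −20 → 23 °C; then piperidinium acetate (0.5 equiv), 40 °C
Reagents that add atoms: none
Why: Proposed new method: condensation of the amine with the aldehyde gives an α,β-unsaturated iminium ion, the dienol of the ketone (C5 is α to the C6 carbonyl and allylic to the 6Z alkene) adds through C5 to the β-carbon C10, hydrolysis frees aldehyde 13, and the C7 enol of the same ketone then attacks C8 and water is lost to give the ring B enone. The closest known reaction types are iminium-catalysed conjugate additions to β,β-disubstituted enals (hydride and nitroalkane donors, which also converge E/Z mixtures) and amine-salt-mediated intramolecular Michael and aldol condensations of the Robinson type; what is new is a ketone enol as the donor at a quaternary β-carbon. Ring A closes 6-exo-trig with the enol double bond exocyclic and the Z alkene inside the new ring, and ring B closes 6-(enolendo)-exo-trig followed by dehydration. The only stereocentre that has to be set is the quaternary C10: the tert-butyl group of the S catalyst shields one face of the E iminium ion, so C5 should bond to the Re face of C10, which corresponds to 4aR. The step needs C5 and not C7 as the Michael donor and C7 and not C9 as the aldol donor, which ring size secures (the alternatives give eight- and four-membered rings), and α- and not γ-attack of the dienol, which the Z geometry inherited from the Birch ring secures because only C5 can reach C10. The C5 configuration is left open here and is set in step 10.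

Step 10
Reactants: 14 (4aR)-4a,8-dimethyl-2-(propan-2-yl)-4a,5,6,8a-tetrahydronaphthalen-1(4H)-one (both C8a epimers)
Product: 15 (4aR,8aR)-4a,8-dimethyl-2-(propan-2-yl)-4a,5,6,8a-tetrahydronaphthalen-1(4H)-one
Conditions: LiN(SiMe3)2 (1.1 equiv), THF, −78 °C; then AcOH in THF, −78 °C
Reagents that add atoms: none
Why: Kinetic α'-deprotonation of the enone at the doubly activated C5–H gives one extended enolate from both epimers, and kinetic α-protonation anti to the adjacent angular methyl should give the trans ring fusion with the ring A alkene left out of conjugation (stereoconvergent kinetic protonation).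

Step 11
Reactants: 15 (4aR,8aR)-4a,8-dimethyl-2-(propan-2-yl)-4a,5,6,8a-tetrahydronaphthalen-1(4H)-one
Product: 17 (1R,2S,4aR,8aR)-4a,8-dimethyl-2-(propan-2-yl)-1,2,3,4,4a,5,6,8a-octahydronaphthalen-1-ol, via saturated ketone 16 (not isolated)
Conditions: LiBH(s-Bu)3 (1.1 equiv), THF, −78 °C; AcOH (1.2 equiv), −78 °C; then LiBH(s-Bu)3 (2 equiv), −78 → 0 °C; aq. NaOH, H2O2
Reagents that add atoms: none
Why: Conjugate reduction of the β-unsubstituted enone followed by axial protonation at C7 should place the isopropyl group equatorial, and the second hydride should attack the ketone from the face opposite the 1,3-diaxial angular methyl to give the axial 6β-alcohol.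

Step 12
Reactants: 17 (1R,2S,4aR,8aR)-4a,8-dimethyl-2-(propan-2-yl)-1,2,3,4,4a,5,6,8a-octahydronaphthalen-1-ol, 18 2,2-dimethyl-1,3-dioxane-4,6-dione
Product: 19 3-{[(1R,2S,4aR,8aR)-4a,8-dimethyl-2-(propan-2-yl)-1,2,3,4,4a,5,6,8a-octahydronaphthalen-1-yl]oxy}-3-oxopropanoic acid
Conditions: toluene, 100 °C
Reagents that add atoms: none
Why: Acylative ring opening of the dioxanedione by the alcohol with loss of acetone is a small, neutral acylation that should reach the hindered axial hydroxyl and leaves its configuration untouched.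

Step 13
Reactants: 19 3-{[(1R,2S,4aR,8aR)-4a,8-dimethyl-2-(propan-2-yl)-1,2,3,4,4a,5,6,8a-octahydronaphthalen-1-yl]oxy}-3-oxopropanoic acid, 20 4-hydroxybenzaldehyde
Product: 21 (1R,2S,4aR,8aR)-4a,8-dimethyl-2-(propan-2-yl)-1,2,3,4,4a,5,6,8a-octahydronaphthalen-1-yl (2E)-3-(4-hydroxyphenyl)prop-2-enoate
Conditions: pyridine, piperidine (cat.), 80 °C
Reagents that add atoms: none
Why: Knoevenagel–Doebner condensation of the malonic half ester with the aldehyde and decarboxylation should give the E cinnamate directly without protecting the phenol.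

**Compound list**

1 | 3-methylanisole | COc1cccc(C)c1 | starting material
2 | 1-methoxy-5-methylcyclohexa-1,4-diene | COC1=CCC=C(C)C1 | intermediate
3 | methyl (3Z)-6-hydroxy-3-methylhex-3-enoate | COC(=O)C/C(C)=C\CCO | intermediate
4 | (3Z)-6-hydroxy-N-methoxy-N,3-dimethylhex-3-enamide (not isolated) | CON(C)C(=O)C/C(C)=C\CCO | intermediate
5 | (6Z)-9-hydroxy-2,6-dimethylnon-6-en-4-one | CC(C)CC(=O)C/C(C)=C\CCO | intermediate
6 | (6Z)-9-iodo-2,6-dimethylnon-6-en-4-one | CC(C)CC(=O)C/C(C)=C\CCI | intermediate
7 | ethyl 3-oxobutanoate | CCOC(=O)CC(C)=O | starting material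
8 | ethyl (2E)-3-{[(trifluoromethyl)sulfonyl]oxy}but-2-enoate | CCOC(=O)/C=C(\C)OS(=O)(=O)C(F)(F)F | intermediate
9 | [(3Z)-4,8-dimethyl-6-oxonon-3-en-1-yl]zinc iodide (not isolated) | CC(C)CC(=O)C/C(C)=C\CC[Zn]I | intermediate
10 | ethyl (2E,6Z)-3,7,11-trimethyl-9-oxododeca-2,6-dienoate | CCOC(=O)/C=C(\C)CC/C=C(/C)CC(=O)CC(C)C | intermediate
11 | (2E,6Z)-3,7,11-trimethyldodeca-2,6-diene-1,9-diol (C9 racemic) | OC/C=C(\C)CC/C=C(/C)CC(O)CC(C)C | intermediate
12 | (2E,6Z)-3,7,11-trimethyl-9-oxododeca-2,6-dienal | O=C/C=C(\C)CC/C=C(/C)CC(=O)CC(C)C | intermediate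
13 | 2-[(1R)-1,3-dimethyl-2-(3-methylbutanoyl)cyclohex-3-en-1-yl]acetaldehyde (both C2 epimers, not isolated) | CC1=CCC[C@](C)(CC=O)C1C(=O)CC(C)C | intermediate
14 | (4aR)-4a,8-dimethyl-2-(propan-2-yl)-4a,5,6,8a-tetrahydronaphthalen-1(4H)-one (both C8a epimers) | CC1=CCC[C@]2(C)CC=C(C(C)C)C(=O)C12 | intermediate
15 | (4aR,8aR)-4a,8-dimethyl-2-(propan-2-yl)-4a,5,6,8a-tetrahydronaphthalen-1(4H)-one (trans-fused) | CC1=CCC[C@]2(C)CC=C(C(C)C)C(=O)[C@@H]12 | intermediate
16 | (2S,4aR,8aR)-4a,8-dimethyl-2-(propan-2-yl)-3,4,4a,5,6,8a-hexahydronaphthalen-1(2H)-one (not isolated) | CC1=CCC[C@]2(C)CC[C@@H](C(C)C)C(=O)[C@@H]12 | intermediate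
17 | (1R,2S,4aR,8aR)-4a,8-dimethyl-2-(propan-2-yl)-1,2,3,4,4a,5,6,8a-octahydronaphthalen-1-ol (eudesm-3-en-6β-ol) | CC1=CCC[C@]2(C)CC[C@@H](C(C)C)[C@@H](O)[C@@H]12 | intermediate
18 | 2,2-dimethyl-1,3-dioxane-4,6-dione | CC1(C)OC(=O)CC(=O)O1 | starting material
19 | 3-{[(1R,2S,4aR,8aR)-4a,8-dimethyl-2-(propan-2-yl)-1,2,3,4,4a,5,6,8a-octahydronaphthalen-1-yl]oxy}-3-oxopropanoic acid | CC1=CCC[C@]2(C)CC[C@@H](C(C)C)[C@@H](OC(=O)CC(=O)O)[C@@H]12 | intermediate
20 | 4-hydroxybenzaldehyde | O=Cc1ccc(O)cc1 | starting material
21 | (1R,2S,4aR,8aR)-4a,8-dimethyl-2-(propan-2-yl)-1,2,3,4,4a,5,6,8a-octahydronaphthalen-1-yl (2E)-3-(4-hydroxyphenyl)prop-2-enoate | CC1=CCC[C@]2(C)CC[C@@H](C(C)C)[C@@H](OC(=O)/C=C/c3ccc(O)cc3)[C@@H]12 | target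

**Summary**

Total step count: 13. Longest linear sequence: 12 steps (steps 1–4 and 6–13, from 1).

Steps most likely to fail:

1. Step 9. The enantioselectivity may erode if the E and Z iminium ions interconvert through the dienamine and both cyclise. The hindered enal may form its iminium ion too slowly. The β,γ-alkene of the ketone may also migrate into conjugation before the Michael step. Fallback, setting out from 12: the two bond formations are run without a chiral catalyst as classical reactions, a DBU-mediated intramolecular Michael addition (MeCN, 0 °C) followed by piperidinium acetate-mediated aldol condensation. This would give 14 together with its enantiomer (4aS)-4a,8-dimethyl-2-(propan-2-yl)-4a,5,6,8a-tetrahydronaphthalen-1(4H)-one F2, by way of 13 and its enantiomer 2-[(1S)-1,3-dimethyl-2-(3-methylbutanoyl)cyclohex-3-en-1-yl]acetaldehyde F1. Step 10 as written would then give 15 and its enantiomer (4aS,8aS)-4a,8-dimethyl-2-(propan-2-yl)-4a,5,6,8a-tetrahydronaphthalen-1(4H)-one F3, which are separated by preparative chromatography on a chiral stationary phase; the route is rejoined at 15.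

2. Step 10. The extended enolate may be protonated at the γ-carbon (giving the conjugated dienone) or on the face syn to the angular methyl, and the base may remove a γ-proton at C9 instead. Fallback, setting out from 14: DBU (CH2Cl2, 23 °C) moves the ring A alkene into conjugation to give the cross-conjugated dienone (4aR)-4a,8-dimethyl-2-(propan-2-yl)-4a,5,6,7-tetrahydronaphthalen-1(4H)-one F4, in which C5 is no longer a stereocentre. LiBH(s-Bu)3 (THF, −78 °C; aq. NH4Cl) reduces the less substituted enone to (2S,4aR)-4a,8-dimethyl-2-(propan-2-yl)-3,4,4a,5,6,7-hexahydronaphthalen-1(2H)-one F5. Isopropenyl acetate with TsOH gives the extended dienol acetate (2S,4aR)-4a,8-dimethyl-2-(propan-2-yl)-2,3,4,4a,5,6-hexahydronaphthalen-1-yl acetate F6. NaBH4 in EtOH/H2O at 0 °C then cleaves the acetate, the dienolate is protonated at C5 and the β,γ-unsaturated ketone is reduced at once (the known deconjugative reduction of dienol esters). This gives 17, where the route is rejoined; step 11 is then not needed.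

3. Step 12. Acylation of the hindered axial alcohol may be slower than thermal decomposition of the acyl donor, and elimination of the alcohol may compete. Fallback, setting out from 17: acryloyl chloride, Et3N and DMAP (CH2Cl2, 0 °C) give the acrylate (1R,2S,4aR,8aR)-4a,8-dimethyl-2-(propan-2-yl)-1,2,3,4,4a,5,6,8a-octahydronaphthalen-1-yl prop-2-enoate F7, the smallest unsaturated acyl group. A Heck reaction with 4-iodophenol (Pd(OAc)2, P(o-tol)3, Et3N, DMF, 90 °C) then builds the E cinnamate and gives 21 directly, where the route is rejoined.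

Further compounds
F1 | step 9 | 2-[(1S)-1,3-dimethyl-2-(3-methylbutanoyl)cyclohex-3-en-1-yl]acetaldehyde (both C2 epimers) | CC1=CCC[C@@](C)(CC=O)C1C(=O)CC(C)C
F2 | step 9 | (4aS)-4a,8-dimethyl-2-(propan-2-yl)-4a,5,6,8a-tetrahydronaphthalen-1(4H)-one (both C8a epimers) | CC1=CCC[C@@]2(C)CC=C(C(C)C)C(=O)C12
F3 | step 9 | (4aS,8aS)-4a,8-dimethyl-2-(propan-2-yl)-4a,5,6,8a-tetrahydronaphthalen-1(4H)-one | CC1=CCC[C@@]2(C)CC=C(C(C)C)C(=O)[C@H]12
F4 | step 10 | (4aR)-4a,8-dimethyl-2-(propan-2-yl)-4a,5,6,7-tetrahydronaphthalen-1(4H)-one | CC1=C2C(=O)C(C(C)C)=CC[C@@]2(C)CCC1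
F5 | step 10 | (2S,4aR)-4a,8-dimethyl-2-(propan-2-yl)-3,4,4a,5,6,7-hexahydronaphthalen-1(2H)-one | CC1=C2C(=O)[C@H](C(C)C)CC[C@@]2(C)CCC1
F6 | step 10 | (2S,4aR)-4a,8-dimethyl-2-(propan-2-yl)-2,3,4,4a,5,6-hexahydronaphthalen-1-yl acetate | CC1=CCC[C@]2(C)CC[C@@H](C(C)C)C(OC(C)=O)=C12
F7 | step 12 | (1R,2S,4aR,8aR)-4a,8-dimethyl-2-(propan-2-yl)-1,2,3,4,4a,5,6,8a-octahydronaphthalen-1-yl prop-2-enoate | CC1=CCC[C@]2(C)CC[C@@H](C(C)C)[C@@H](OC(=O)C=C)[C@@H]12
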